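**Retrosynthetic overview**

- Target 18 is a tridepside A–B–C: ring A is the terminal 2,4-dihydroxy-6-methylbenzoyl unit, ring B the central 2-hydroxy-6-methylbenzoyl unit, ring C the 2-methoxy-6-methylbenzoic acid unit. All three benzene rings are bought; no ring is formed.
- Feature used: O–C2 of ring A and O–C2 of ring B each sit ortho to a depside carbonyl on C1, and the other ortho carbon (C6) carries CH3. Each acyl ring of the deoxy compound therefore has exactly one ortho C–H.
- 18 ⇐ 16 (hydrogenolysis of the 4-nitrobenzyl ester) ⇐ 15 (removal of the ring A 4-O-acetate) ⇐ 11 by twofold carbonyl-directed C–H hydroxylation (A2–O and B2–O bonds).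
- 11 ⇐ phenol 10 + acid chloride 3; 10 ⇐ 9 ⇐ 8 ⇐ 7 ⇐ phenol 6 + the same chloride 3 (acylations by an acid with one ortho substituent only).
- 6 ⇐ 3-methoxy-5-methylphenol 4 by para-formylation; 3 ⇐ 4-hydroxy-2-methylbenzoic acid 1.

Key step: step 9

Remark on the chemistry: the ring C carboxyl is carried as its 4-nitrobenzyl ester. A plain benzyl ester would be at risk of acidolysis and of attack on its phenyl ring in hot CF3CO2H/(CF3CO)2O with a trivalent iodine oxidant. The 4-nitrobenzyl ester should be inert there, is put on by carboxylate alkylation despite the two ortho substituents, and is still removed by hydrogenation at the end.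

**Route**

Step 1
Reactants: 1 4-hydroxy-2-methylbenzoic acid
Product: 2 4-acetoxy-2-methylbenzoic acid
Conditions: Ac2O, H2SO4 (cat.), 60 °C; then H2O
Reagents that add atoms: acetic anhydride, CC(=O)OC(C)=O
Why: Acid-catalysed O-acetylation of the phenol by the anhydride, the standard preparation of acetoxybenzoic acids, leaves the carboxylic acid free after the aqueous quench.

Step 2
Reactants: 2 4-acetoxy-2-methylbenzoic acid
Product: 3 4-acetoxy-2-methylbenzoyl chloride
Conditions: (COCl)2, DMF (cat.), CH2Cl2, 0 °C to rt; concentrated and used crude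
Reagents that add atoms: oxalyl chloride, O=C(Cl)C(=O)Cl
Why: Acid chloride formation with oxalyl chloride under DMF catalysis proceeds under non-nucleophilic conditions that should leave the aryl acetate untouched.

Step 3
Reactants: 4 3-methoxy-5-methylphenol
Product: 6 4-hydroxy-2-methoxy-6-methylbenzaldehyde, via aryl iminium chloride 5 (not isolated)
Conditions: POCl3, DMF, MeCN, 0 °C to rt; then H2O, 50 °C
Reagents that add atoms: N,N-dimethylformamide, CN(C)C=O; water, O
Why: Vilsmeier–Haack formylation, in which the chloroiminium electrophile should attack para to the free hydroxyl (the strongest donor) at the carbon between OMe and CH3, as is usual for 3-alkoxyphenols; the chelated, much less polar ortho-hydroxy isomer expected as minor product should be removed by chromatography.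

Step 4
Reactants: 6 4-hydroxy-2-methoxy-6-methylbenzaldehyde; 3 4-acetoxy-2-methylbenzoyl chloride
Product: 7 4-formyl-3-methoxy-5-methylphenyl 4-acetoxy-2-methylbenzoate
Conditions: pyridine, CH2Cl2, 0 °C to rt
Reagents that add atoms: none
Why: Einhorn acylation of an acidic para-formyl phenol by an acid chloride with a single ortho substituent should be fast at 0 °C and outpace any acetyl transfer.

Step 5
Reactants: 7 4-formyl-3-methoxy-5-methylphenyl 4-acetoxy-2-methylbenzoate
Product: 8 4-[(4-acetoxy-2-methylbenzoyl)oxy]-2-methoxy-6-methylbenzoic acid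
Conditions: NaClO2, NaH2PO4, 2-methyl-2-butene, t-BuOH/THF/H2O, rt
Reagents that add atoms: sodium chlorite NaClO2, [Na+].[O-]Cl=O
Why: Pinnick (Lindgren) oxidation converts hindered aryl aldehydes to acids near pH 4 with the alkene trapping HOCl, conditions to which the two aryl esters should be inert.

Step 6
Reactants: 8 4-[(4-acetoxy-2-methylbenzoyl)oxy]-2-methoxy-6-methylbenzoic acid
Product: 9 4-nitrobenzyl 4-[(4-acetoxy-2-methylbenzoyl)oxy]-2-methoxy-6-methylbenzoate
Conditions: 4-nitrobenzyl bromide, KHCO3, DMF, rt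
Reagents that add atoms: 4-nitrobenzyl bromide, O=[N+]([O-])c1ccc(CBr)cc1
Why: SN2 alkylation of the carboxylate at a benzylic bromide is insensitive to the two ortho substituents that would slow a Fischer or Steglich esterification, and bicarbonate is too weak a base to cleave the aryl esters.

Step 7
Reactants: 9 4-nitrobenzyl 4-[(4-acetoxy-2-methylbenzoyl)oxy]-2-methoxy-6-methylbenzoate
Product: 10 4-nitrobenzyl 4-[(4-hydroxy-2-methylbenzoyl)oxy]-2-methoxy-6-methylbenzoate
Conditions: H2NNH2·AcOH, DMF, 0 °C to rt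
Reagents that add atoms: none
Why: Chemoselective hydrazinolysis, in which the unhindered aryl acetate should react with the alpha-effect nucleophile far faster than the conjugated, ortho-methylated aryl benzoate or the doubly ortho-substituted alkyl ester.

Step 8
Reactants: 10 4-nitrobenzyl 4-[(4-hydroxy-2-methylbenzoyl)oxy]-2-methoxy-6-methylbenzoate; 3 4-acetoxy-2-methylbenzoyl chloride
Product: 11 4-nitrobenzyl 4-{[4-(4-acetoxy-2-methylbenzoyloxy)-2-methylbenzoyl]oxy}-2-methoxy-6-methylbenzoate
Conditions: pyridine, DMAP (cat.), CH2Cl2, 0 °C to rt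
Reagents that add atoms: none
Why: A second Einhorn acylation with the same singly ortho-substituted acid chloride on an unhindered phenol should complete the deoxy tridepside without any phenol differentiation.

Step 9
Reactants: 11 4-nitrobenzyl 4-{[4-(4-acetoxy-2-methylbenzoyloxy)-2-methylbenzoyl]oxy}-2-methoxy-6-methylbenzoate
Product: 15 4-nitrobenzyl 4-{[4-(4-acetoxy-2-hydroxy-6-methylbenzoyloxy)-2-hydroxy-6-methylbenzoyl]oxy}-2-methoxy-6-methylbenzoate, via ring A mono(trifluoroacetate) 12 (not isolated), via ring B mono(trifluoroacetate) 13 (not isolated), via bis(trifluoroacetate) 14 (not isolated)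
Conditions: [RuCl2(p-cymene)]2 (10 mol %), PhI(OCOCF3)2 (3 equiv), CF3CO2H/(CF3CO)2O (3:1), 70 °C; then H2O/THF, rt
Reagents that add atoms: bis(trifluoroacetoxy)iodobenzene PhI(OCOCF3)2, O=C(O[I](OC(=O)C(F)(F)F)c1ccccc1)C(F)(F)F; trifluoroacetic acid (solvent, its carboxylate exchanges with those on iodine and ruthenium), OC(=O)C(F)(F)F
Why: Proposed new method: in the acidic medium [RuCl2(p-cymene)]2 should give a cationic divalent ruthenium trifluoroacetate that is bound by each depside carbonyl oxygen and, by carboxylate-assisted metalation, cleaves the only ortho C–H of that acyl ring (C6 of each 2-methylbenzoyl unit, the other ortho carbon carrying methyl) to form a five-membered ruthenacycle; oxidation by the trivalent iodine reagent to tetravalent ruthenium and C–O reductive elimination then give the aryl trifluoroacetate, which the anhydride keeps acylated and so shielded from further oxidation until water frees the phenol. The closest known reaction type is the ruthenium-catalysed, ester-directed ortho C–H hydroxylation of alkyl benzoates under these conditions, which has not been shown twice in one molecule or with aryl benzoates as the directing esters. No ring is closed and no stereocentre is formed. The step needs acyl-side metalation (five-membered chelate) to beat metalation of the O-aryl rings through six-membered chelates (ring B C5 through the A–B carbonyl, ring C C3 and C5 through the B–C carbonyl, ring A C3 and C5 through the acetate), which the smaller planar chelate of a weakly coordinating carbonyl should secure, helped at ring C by the two flanking substituents at each free position. Ring C cannot be oxygenated through its own ester because both its ortho carbons carry OMe and CH3, and the nitrobenzyl ring is too electron-poor and too remote to react. Either mono-oxygenated stage, 12 or 13, may form first and both lead to 14.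

Step 10
Reactants: 15 4-nitrobenzyl 4-{[4-(4-acetoxy-2-hydroxy-6-methylbenzoyloxy)-2-hydroxy-6-methylbenzoyl]oxy}-2-methoxy-6-methylbenzoate
Product: 16 4-nitrobenzyl 4-{[4-(2,4-dihydroxy-6-methylbenzoyloxy)-2-hydroxy-6-methylbenzoyl]oxy}-2-methoxy-6-methylbenzoate
Conditions: H2NNH2·AcOH (1.1 equiv), DMF, 0 °C
Reagents that add atoms: none
Why: Chemoselective hydrazinolysis as in step 7, the acetate being the only unhindered ester while both depside carbonyls are flanked by an ortho methyl and a hydrogen-bonded ortho hydroxyl, with one equivalent of reagent at 0 °C to limit attack there.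

Step 11
Reactants: 16 4-nitrobenzyl 4-{[4-(2,4-dihydroxy-6-methylbenzoyloxy)-2-hydroxy-6-methylbenzoyl]oxy}-2-methoxy-6-methylbenzoate
Product: 18 4-{[4-(2,4-dihydroxy-6-methylbenzoyloxy)-2-hydroxy-6-methylbenzoyl]oxy}-2-methoxy-6-methylbenzoic acid (CNP0283563.0), via 4-aminobenzyl ester 17 (not isolated)
Conditions: H2 (1 atm), Pd/C, EtOAc/THF, rt; dilute HCl wash
Reagents that add atoms: none
Why: Catalytic hydrogenation reduces the nitro group and then hydrogenolyses the benzylic C–O bond of the 4-aminobenzyl ester under neutral conditions that should leave the aryl esters and phenols intact, the 4-methylaniline formed being removed by the acid wash.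

**Compound list**

1 | 4-hydroxy-2-methylbenzoic acid | Cc1cc(O)ccc1C(=O)O | starting material
2 | 4-acetoxy-2-methylbenzoic acid | CC(=O)Oc1ccc(C(=O)O)c(C)c1 | intermediate
3 | 4-acetoxy-2-methylbenzoyl chloride | CC(=O)Oc1ccc(C(Cl)=O)c(C)c1 | intermediate
4 | 3-methoxy-5-methylphenol | COc1cc(C)cc(O)c1 | starting material
5 | (4-hydroxy-2-methoxy-6-methylbenzylidene)dimethyliminium chloride | COc1cc(O)cc(C)c1C=[N+](C)C.[Cl-] | intermediate (not isolated)
6 | 4-hydroxy-2-methoxy-6-methylbenzaldehyde | COc1cc(O)cc(C)c1C=O | intermediate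
7 | 4-formyl-3-methoxy-5-methylphenyl 4-acetoxy-2-methylbenzoate | COc1cc(OC(=O)c2ccc(OC(C)=O)cc2C)cc(C)c1C=O | intermediate
8 | 4-[(4-acetoxy-2-methylbenzoyl)oxy]-2-methoxy-6-methylbenzoic acid | COc1cc(OC(=O)c2ccc(OC(C)=O)cc2C)cc(C)c1C(=O)O | intermediate
9 | 4-nitrobenzyl 4-[(4-acetoxy-2-methylbenzoyl)oxy]-2-methoxy-6-methylbenzoate | COc1cc(OC(=O)c2ccc(OC(C)=O)cc2C)cc(C)c1C(=O)OCc1ccc([N+](=O)[O-])cc1 | intermediate
10 | 4-nitrobenzyl 4-[(4-hydroxy-2-methylbenzoyl)oxy]-2-methoxy-6-methylbenzoate | COc1cc(OC(=O)c2ccc(O)cc2C)cc(C)c1C(=O)OCc1ccc([N+](=O)[O-])cc1 | intermediate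
11 | 4-nitrobenzyl 4-{[4-(4-acetoxy-2-methylbenzoyloxy)-2-methylbenzoyl]oxy}-2-methoxy-6-methylbenzoate | COc1cc(OC(=O)c2ccc(OC(=O)c3ccc(OC(C)=O)cc3C)cc2C)cc(C)c1C(=O)OCc1ccc([N+](=O)[O-])cc1 | intermediate (key-step precursor)
12 | ring A mono(trifluoroacetate): 11 with OCOCF3 at the free ortho carbon of ring A | COc1cc(OC(=O)c2ccc(OC(=O)c3c(OC(=O)C(F)(F)F)cc(OC(C)=O)cc3C)cc2C)cc(C)c1C(=O)OCc1ccc([N+](=O)[O-])cc1 | intermediate (not isolated)
13 | ring B mono(trifluoroacetate): 11 with OCOCF3 at the free ortho carbon of ring B | COc1cc(OC(=O)c2c(OC(=O)C(F)(F)F)cc(OC(=O)c3ccc(OC(C)=O)cc3C)cc2C)cc(C)c1C(=O)OCc1ccc([N+](=O)[O-])cc1 | intermediate (not isolated)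
14 | bis(trifluoroacetate) of 15 | COc1cc(OC(=O)c2c(OC(=O)C(F)(F)F)cc(OC(=O)c3c(OC(=O)C(F)(F)F)cc(OC(C)=O)cc3C)cc2C)cc(C)c1C(=O)OCc1ccc([N+](=O)[O-])cc1 | intermediate (not isolated)
15 | 4-nitrobenzyl 4-{[4-(4-acetoxy-2-hydroxy-6-methylbenzoyloxy)-2-hydroxy-6-methylbenzoyl]oxy}-2-methoxy-6-methylbenzoate | COc1cc(OC(=O)c2c(O)cc(OC(=O)c3c(O)cc(OC(C)=O)cc3C)cc2C)cc(C)c1C(=O)OCc1ccc([N+](=O)[O-])cc1 | intermediate (key-step product)
16 | 4-nitrobenzyl 4-{[4-(2,4-dihydroxy-6-methylbenzoyloxy)-2-hydroxy-6-methylbenzoyl]oxy}-2-methoxy-6-methylbenzoate | COc1cc(OC(=O)c2c(O)cc(OC(=O)c3c(O)cc(O)cc3C)cc2C)cc(C)c1C(=O)OCc1ccc([N+](=O)[O-])cc1 | intermediate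
17 | 4-aminobenzyl 4-{[4-(2,4-dihydroxy-6-methylbenzoyloxy)-2-hydroxy-6-methylbenzoyl]oxy}-2-methoxy-6-methylbenzoate | COc1cc(OC(=O)c2c(O)cc(OC(=O)c3c(O)cc(O)cc3C)cc2C)cc(C)c1C(=O)OCc1ccc(N)cc1 | intermediate (not isolated)
18 | 4-{[4-(2,4-dihydroxy-6-methylbenzoyloxy)-2-hydroxy-6-methylbenzoyl]oxy}-2-methoxy-6-methylbenzoic acid | COc1cc(OC(=O)c2c(C)cc(OC(=O)c3c(C)cc(O)cc3O)cc2O)cc(C)c1C(=O)O | target

**Step count**

Total steps: 11. Longest linear sequence: 10 steps (1 → 2 → 3 → 7 → 8 → 9 → 10 → 11 → 15 → 16 → 18; steps 1, 2 and 4 to 11).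

**Steps most likely to fail**

1. Step 9 (proposed new method).
   - What may go wrong: metalation on the O-aryl side through the six-membered chelates (ring B C5, or ring A through the acetate) would give regioisomeric phenols. The second oxygenation may stall after the first. The trivalent iodine reagent may oxidise or arylate the anisole ring C. The ester links may scramble in the hot acid.
   - Fallback (known chemistry; sets out from 6, comes back at 18): the two hydroxyls are bought with the orsellinic building blocks instead of being made.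
     - Methyl 2,4-dihydroxy-6-methylbenzoate is benzylated at its non-chelated 4-OH (BnBr, K2CO3, acetone) to give methyl 4-(benzyloxy)-2-hydroxy-6-methylbenzoate F1.
     - Saponification (KOH, aqueous DMSO, 90 °C) gives 4-(benzyloxy)-2-hydroxy-6-methylbenzoic acid F2.
     - F2 is condensed through its mixed trifluoroacetic anhydride ((CF3CO)2O, toluene, rt) with the non-chelated 4-OH of 2,4-dihydroxy-6-methylbenzaldehyde to give 4-formyl-3-hydroxy-5-methylphenyl 4-(benzyloxy)-2-hydroxy-6-methylbenzoate F3.
     - Lindgren oxidation (NaClO2, H2NSO3H, aqueous dioxane) gives 4-{[4-(benzyloxy)-2-hydroxy-6-methylbenzoyl]oxy}-2-hydroxy-6-methylbenzoic acid F4.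
     - The same anhydride condensation of F4 with phenol 6 gives 4-formyl-3-methoxy-5-methylphenyl 4-{[4-(benzyloxy)-2-hydroxy-6-methylbenzoyl]oxy}-2-hydroxy-6-methylbenzoate F5.
     - A second Lindgren oxidation gives 4-[(4-{[4-(benzyloxy)-2-hydroxy-6-methylbenzoyl]oxy}-2-hydroxy-6-methylbenzoyl)oxy]-2-methoxy-6-methylbenzoic acid F6.
     - Hydrogenolysis of the benzyl ether (H2, Pd/C, EtOAc) gives 18.

2. Step 10.
   - What may go wrong: once the depside carbonyls carry ortho hydroxyls, intramolecular assistance may let hydrazine cleave the A–B or B–C ester at a rate that competes with acetate removal, or acyl groups may migrate.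
   - Fallback (sets out from 11, comes back at 16): the acetate is removed before any ortho hydroxyl exists and the phenol is masked only in the flask.
     - Hydrazinolysis of 11 (H2NNH2·AcOH, DMF, 0 °C) gives 4-nitrobenzyl 4-{[4-(4-hydroxy-2-methylbenzoyloxy)-2-methylbenzoyl]oxy}-2-methoxy-6-methylbenzoate F7.
     - F7 is dissolved in CF3CO2H/(CF3CO)2O so that, before the oxidant is added, the phenol is converted into its ring A 4-O-trifluoroacetate F8.
     - The hydroxylation of step 9 then gives the tris(trifluoroacetate) F9, and the aqueous work-up frees all three phenols to give 16 directly.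

3. Step 3.
   - What may go wrong: poor site selectivity of the formylation, with attack ortho to the hydroxyl (para to OMe) competing with the wanted para attack and lowering the supply of 6.
   - Fallback (sets out from 3, comes back at 7; 4, 5 and 6 are bypassed): the formyl position is bought.
     - Acid chloride 3 acylates commercial 2,4-dihydroxy-6-methylbenzaldehyde at its non-chelated 4-OH (pyridine, CH2Cl2, 0 °C) to give 4-formyl-3-hydroxy-5-methylphenyl 4-acetoxy-2-methylbenzoate F10.
     - Mitsunobu O-methylation of the chelated 2-OH (MeOH, PPh3, diisopropyl azodicarboxylate, THF) gives 7.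

**Further compounds**

F1 | step 9 | methyl 4-(benzyloxy)-2-hydroxy-6-methylbenzoate | COC(=O)c1c(C)cc(OCc2ccccc2)cc1O
F2 | step 9 | 4-(benzyloxy)-2-hydroxy-6-methylbenzoic acid | Cc1cc(OCc2ccccc2)cc(O)c1C(=O)O
F3 | step 9 | 4-formyl-3-hydroxy-5-methylphenyl 4-(benzyloxy)-2-hydroxy-6-methylbenzoate | Cc1cc(OCc2ccccc2)cc(O)c1C(=O)Oc1cc(C)c(C=O)c(O)c1
F4 | step 9 | 4-{[4-(benzyloxy)-2-hydroxy-6-methylbenzoyl]oxy}-2-hydroxy-6-methylbenzoic acid | Cc1cc(OCc2ccccc2)cc(O)c1C(=O)Oc1cc(C)c(C(=O)O)c(O)c1
F5 | step 9 | 4-formyl-3-methoxy-5-methylphenyl 4-{[4-(benzyloxy)-2-hydroxy-6-methylbenzoyl]oxy}-2-hydroxy-6-methylbenzoate | Cc1cc(OCc2ccccc2)cc(O)c1C(=O)Oc1cc(C)c(C(=O)Oc2cc(C)c(C=O)c(OC)c2)c(O)c1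
F6 | step 9 | 4-[(4-{[4-(benzyloxy)-2-hydroxy-6-methylbenzoyl]oxy}-2-hydroxy-6-methylbenzoyl)oxy]-2-methoxy-6-methylbenzoic acid | Cc1cc(OCc2ccccc2)cc(O)c1C(=O)Oc1cc(C)c(C(=O)Oc2cc(C)c(C(=O)O)c(OC)c2)c(O)c1
F7 | step 10 | 4-nitrobenzyl 4-{[4-(4-hydroxy-2-methylbenzoyloxy)-2-methylbenzoyl]oxy}-2-methoxy-6-methylbenzoate | COc1cc(OC(=O)c2ccc(OC(=O)c3ccc(O)cc3C)cc2C)cc(C)c1C(=O)OCc1ccc([N+](=O)[O-])cc1
F8 | step 10 | ring A 4-O-trifluoroacetate of F7 | COc1cc(OC(=O)c2ccc(OC(=O)c3ccc(OC(=O)C(F)(F)F)cc3C)cc2C)cc(C)c1C(=O)OCc1ccc([N+](=O)[O-])cc1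
F9 | step 10 | tris(trifluoroacetate) of 16 | COc1cc(OC(=O)c2c(OC(=O)C(F)(F)F)cc(OC(=O)c3c(OC(=O)C(F)(F)F)cc(OC(=O)C(F)(F)F)cc3C)cc2C)cc(C)c1C(=O)OCc1ccc([N+](=O)[O-])cc1
F10 | step 3 | 4-formyl-3-hydroxy-5-methylphenyl 4-acetoxy-2-methylbenzoate | CC(=O)Oc1ccc(C(=O)Oc2cc(C)c(C=O)c(O)c2)c(C)c1
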